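All constants are those of an exercise.

A micromole per litre is the unit to think in here: the enzyme charged is 7.98 µM and the impurity that kills it is 3.6 µM, against a starting material at 0.14 M.

starting material 0.14 M; second substrate 1.00 equiv; enzyme 0.0057 mol%; impurity 3.6 µM

    starting material + enzyme ⇌ complex A (K1 = 9.4 L mol⁻¹, k1 = 23000 L mol⁻¹ s⁻¹)
    complex A → enzyme + target (k2 = 350 s⁻¹)
    second substrate + enzyme ⇌ complex B (K3 = 110 L mol⁻¹, k3 = 46000 L mol⁻¹ s⁻¹)
    complex B → enzyme + second product (k4 = 210 s⁻¹)
    enzyme + impurity → spent catalyst (k5 = 5000 L mol⁻¹ s⁻¹)
    2 second substrate → self-condensation product (k6 = 0.059 L mol⁻¹ s⁻¹)

* apparent order in enzyme when 5.0 % of the starting material are converted (percent change of the rate of making target for one percent more enzyme charged)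

Counting both falling back and going on, complex A lasts about 3.58 × 10⁻⁴ s and complex B about 0.00159 s, far less than the 1.01 min first half-life of second substrate by self-condensation, so each complex holds steady and the two substrates compete for the same enzyme (competitive inhibition). Each substrate's strength is its Michaelis constant, the breakdown of its complex over its formation: 0.122 M for starting material and 0.0137 M for second substrate. With the charges, the enzyme is spread over 12.4 parts, one of them free, and complex B holds 0.827 of the working enzyme. So one percent more [second substrate] costs about that fraction of a percent of rate.

The opening rate, 0.0156 M min⁻¹, reaches 5.0 % conversion in 0.450 min. The second substrate that the enzyme uses is tied to conversion, but self-condensation runs by the clock, with a first half-life of 1.01 min. More enzyme shortens the clock, so at equal conversion more [second substrate] survives. By self-condensation alone, the [second substrate] kept goes as one over one plus time per half-life. Multiply that sensitivity by the share above and you have the pull, the amount of order that the surviving second substrate takes away: 0.255.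

The impurity pushes the other way. At the free share it spends 3.92 % of the catalyst by then, a nearly fixed amount, which lifts the order to 1.04. My order is the lift less the pull: 0.786.

The forecast says 0.87, from a lift of about 1.04 and this ground: “More enzyme also means less time for the second substrate to self-condense”. My figure is lower than the forecast's.

The flask gives 0.87, so at this moment one percent more enzyme brings that many percent more rate of making target. At that conversion, 3.85 % of the catalyst is spent catalyst, which makes the lift 1.04. Take the pull of 0.255 from that lift and you stand at 0.785. This flask's own gap between lift and order is 0.167.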